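**Plan**
1. Numbering: ring A is the dearomatised ring, with C1 (C=O), C2 (butanoyl), C3 (C-OH), C4 (quaternary; CH3 and prenyl), C5 (C-OH) and C6 (bridge carbon). Ring B is the arene.
2. Cuts: first the C6-CH2 bond of the methylene bridge (ring B leaves as an ortho-quinone methide), then C5-C6 and C2-C3 of ring A in one operation.
3. Enabling feature: ring A is a cyclohexane-1,3,5-trione in which C3-C4-C5 is a 2,2-disubstituted malonyl unit without α-hydrogen. C6-C1-C2 and the exocyclic butanoyl group are the intact chain of heptane-2,4-dione, which is a 1,3-dinucleophile as its dianion.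
4. Forward: ring B is bought as phloroglucinol. Ring A, the only ring that is closed, arises by a [3+3] union of a malonyl chloride half ester with the diketone dianion, and the two halves are then joined through the bridge.
5. Stereochemistry: C4 is set by asymmetric phase-transfer prenylation of a mixed methylmalonate. Its two different esters become C5 (acid chloride) and C3 (ester), so the regiochemistry of the annulation carries the configuration. Ring A must be closed with C2 already acylated, because the unacylated trione is achiral.

Key step: step 6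

Assumption: the (S,S)-catalyst is taken to shield the same enolate face with prenyl bromide as with other allylic and benzylic bromides, which corresponds to the (S)-diester (otherwise the commercial (R,R)-catalyst is used); enolised triketones are drawn, and given CIP descriptors, in the tautomer of the target SMILES.

Step 1
Reactants: 1 2,2,5-trimethyl-1,3-dioxane-4,6-dione (methyl Meldrum's acid); 2 tert-butanol
Product: 3 3-tert-butoxy-2-methyl-3-oxopropanoic acid (racemic)
Conditions: t-BuOH (solvent), reflux
Reagents that add atoms: none
Why: Alcoholysis of a Meldrum's acid (nucleophilic acyl substitution at the activated cyclic acylal with loss of acetone) stops at the malonic half ester because the carboxylic acid formed is inert to further attack.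

Step 2
Reactants: 3 3-tert-butoxy-2-methyl-3-oxopropanoic acid; 4 2,2-diphenylethanol
Product: 5 1-tert-butyl 3-(2,2-diphenylethyl) 2-methylpropanedioate (racemic)
Conditions: DCC, 4-(dimethylamino)pyridine (cat.), CH2Cl2, 0 → 23 °C
Reagents that add atoms: none
Why: Steglich esterification couples the free acid with the primary alcohol under neutral conditions that leave the tert-butyl ester untouched.

Step 3
Reactants: 5 1-tert-butyl 3-(2,2-diphenylethyl) 2-methylpropanedioate; 6 1-bromo-3-methylbut-2-ene (prenyl bromide)
Product: 7 1-tert-butyl 3-(2,2-diphenylethyl) (S)-2-methyl-2-(3-methylbut-2-enyl)propanedioate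
Conditions: (S,S)-3,4,5-trifluorophenyl-NAS bromide (C56H34BrF6N, N-spiro bis-binaphthyl ammonium bromide, 5 mol %), 50% aq KOH, toluene, −40 °C
Reagents that add atoms: none
Why: In this asymmetric phase-transfer alkylation, a reaction type established for this malonate class with allylic bromides, the chiral ammonium cation shields one face of the enolate of 5, whose orientation is fixed by the bulky tert-butyl and the π-stacking 2,2-diphenylethyl ester, so that SN2 attack on the primary carbon of 6 should set C4 as S.

Step 4
Reactants: 7 1-tert-butyl 3-(2,2-diphenylethyl) (S)-2-methyl-2-(3-methylbut-2-enyl)propanedioate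
Product: 9 (R)-2-[(2,2-diphenylethoxy)carbonyl]-2,5-dimethylhex-4-enoic acid, via trimethylsilyl ester 8 (not isolated)
Conditions: TMSOTf, 2,6-lutidine, CH2Cl2, 0 → 23 °C; pH 4 phosphate buffer
Reagents that add atoms: none
Why: In this silyl triflate dealkylation of a tert-butyl ester, O-silylation and loss of the tert-butyl group as isobutene to the hindered base give 8, which water cleaves on work-up, so that the primary ester, the acid-sensitive prenyl alkene and the quaternary centre are not affected (the descriptor changes by priority only).

Step 5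
Reactants: 9 (R)-2-[(2,2-diphenylethoxy)carbonyl]-2,5-dimethylhex-4-enoic acid
Product: 10 2,2-diphenylethyl (S)-2-(chlorocarbonyl)-2,5-dimethylhex-4-enoate
Conditions: 1-chloro-N,N,2-trimethylprop-1-en-1-amine, CH2Cl2, 0 → 23 °C, used crude
Reagents that add atoms: 1-chloro-N,N,2-trimethylprop-1-en-1-amine CC(C)=C(Cl)N(C)C
Why: Acid chloride formation with an α-chloroenamine runs under neutral conditions without HCl that could add to the prenyl double bond, and because C4 carries no hydrogen neither ketene formation nor racemisation is possible.

Step 6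
Reactants: 10 2,2-diphenylethyl (S)-2-(chlorocarbonyl)-2,5-dimethylhex-4-enoate; 11 heptane-2,4-dione
Product: 14 (R)-2-butanoyl-3,5-dihydroxy-4-methyl-4-(3-methylbut-2-enyl)cyclohexa-2,5-dien-1-one, via dilithium dienediolate 12 (not isolated), via open-chain triketo ester 13 (not isolated)
Conditions: 11 (2.1 equiv), LiN(iPr)2 (4.1 equiv), THF, 0 °C; 10, −78 → 23 °C, then 45 °C; 1 M HCl, 0 °C; extraction of 14 into aq NaHCO3
Reagents that add atoms: none
Why: Mechanism: the terminal carbon of dienediolate 12 (future C6), the last-formed and most basic site, attacks only the acid chloride carbonyl of 10 (future C5), a proton shift to the second equivalent of 12 turns the product into the dianion of 13, and its central carbon (future C2) then adds to the remaining ester carbonyl (future C3) and expels 2,2-diphenylethoxide. The closest known reaction types are the γ-acylation of 1,3-diketone dianions to 1,3,5-triketones and the Dieckmann (intramolecular Claisen) cyclisation of 3,5,7-trioxo esters to 2-acylphloroglucinols, which here must stop at the trione because C4 is quaternary. Ring A closes in the 6-(enolexo)-exo-trig mode, favoured by the geminal substituents at C4 and made irreversible by double deprotonation of the β-triketone 14. No stereocentre is created: C4 comes from 10, has no hydrogen and keeps all four bonds, so the configuration is retained and only the descriptor changes from S to R. The selectivity needed is the pairing C6 to C5 and C2 to C3, since the reverse pairing would give the enantiomer, and it is secured by the two reactivity gaps acid chloride over ester and terminal carbanion over central enolate, while kinetic removal of a methyl rather than a propyl-chain proton from the monoanion of 11 fixes the constitution. O-Acylation to the six-membered enol lactone is reversible under the released alkoxide and drains to the C-acylated product.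

Step 7
Reactants: 15 phloroglucinol; 16 butanoyl chloride
Product: 17 1-(2,4,6-trihydroxyphenyl)butan-1-one
Conditions: AlCl3 (3.5 equiv), CH2Cl2-MeNO2, 0 → 40 °C; aq HCl
Reagents that add atoms: none
Why: Friedel-Crafts acylation of the very electron-rich arene stops after one acyl group because the chelated aryl ketone deactivates the ring.

Step 8
Reactants: 17 1-(2,4,6-trihydroxyphenyl)butan-1-one
Product: 18 1-(2,6-dihydroxy-4-methoxyphenyl)butan-1-one
Conditions: Me2SO4 (1.0 equiv), K2CO3 (1.0 equiv), acetone, 23 °C → reflux
Reagents that add atoms: dimethyl sulfate COS(=O)(=O)OC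
Why: Williamson-type O-methylation is selective for the 4-hydroxyl group, the most acidic one, since both ortho hydroxyl groups are tied up in hydrogen bonds to the ketone, and one equivalent of base and electrophile limits overalkylation.

Step 9
Reactants: 18 1-(2,6-dihydroxy-4-methoxyphenyl)butan-1-one
Product: 19 1-{3-[(dimethylamino)methyl]-2,6-dihydroxy-4-methoxyphenyl}butan-1-one
Conditions: 37% aq CH2O (1.0 equiv), 40% aq Me2NH (1.1 equiv), EtOH, 0 → 23 °C
Reagents that add atoms: formaldehyde C=O; dimethylamine CNC
Why: The Mannich reaction takes place at one of the two equivalent free positions of the symmetrical ketone 18 and is held at the mono stage by stoichiometry and low temperature.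

Step 10
Reactants: 14 (R)-2-butanoyl-3,5-dihydroxy-4-methyl-4-(3-methylbut-2-enyl)cyclohexa-2,5-dien-1-one; 19 1-{3-[(dimethylamino)methyl]-2,6-dihydroxy-4-methoxyphenyl}butan-1-one
Product: 21 elaphopilosin A, via ortho-quinone methide 20 (not isolated)
Conditions: 1,4-dioxane, 80 °C, argon sweep
Reagents that add atoms: none
Why: The acidic trione protonates the Mannich base, loss of dimethylamine gives ortho-quinone methide 20, and Michael addition of C6, the only unsubstituted nucleophilic carbon of the enolate of 14, to its exocyclic CH2 is driven by rearomatisation of ring B and does not touch C4.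

**Compound list**
1 | 2,2,5-trimethyl-1,3-dioxane-4,6-dione | CC1C(=O)OC(C)(C)OC1=O | starting material
2 | tert-butanol | CC(C)(C)O | starting material
3 | 3-tert-butoxy-2-methyl-3-oxopropanoic acid (racemic) | CC(C(=O)O)C(=O)OC(C)(C)C | intermediate
4 | 2,2-diphenylethanol | OCC(c1ccccc1)c1ccccc1 | starting material
5 | 1-tert-butyl 3-(2,2-diphenylethyl) 2-methylpropanedioate (racemic) | CC(C(=O)OCC(c1ccccc1)c1ccccc1)C(=O)OC(C)(C)C | intermediate
6 | 1-bromo-3-methylbut-2-ene | CC(C)=CCBr | starting material
7 | 1-tert-butyl 3-(2,2-diphenylethyl) (S)-2-methyl-2-(3-methylbut-2-enyl)propanedioate | O=C(OCC(c1ccccc1)c1ccccc1)[C@](C)(CC=C(C)C)C(=O)OC(C)(C)C | intermediate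
8 | 1-(2,2-diphenylethyl) 3-trimethylsilyl (S)-2-methyl-2-(3-methylbut-2-enyl)propanedioate | O=C(OCC(c1ccccc1)c1ccccc1)[C@](C)(CC=C(C)C)C(=O)O[Si](C)(C)C | intermediate
9 | (R)-2-[(2,2-diphenylethoxy)carbonyl]-2,5-dimethylhex-4-enoic acid | O=C(OCC(c1ccccc1)c1ccccc1)[C@](C)(CC=C(C)C)C(=O)O | intermediate
10 | 2,2-diphenylethyl (S)-2-(chlorocarbonyl)-2,5-dimethylhex-4-enoate | O=C(OCC(c1ccccc1)c1ccccc1)[C@](C)(CC=C(C)C)C(=O)Cl | intermediate
11 | heptane-2,4-dione | CCCC(=O)CC(C)=O | starting material
12 | dilithium hepta-1,3-diene-2,4-diolate | [Li+].[Li+].C=C([O-])C=C([O-])CCC | intermediate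
13 | 2,2-diphenylethyl (R)-2-methyl-2-(3-methylbut-2-enyl)-3,5,7-trioxodecanoate | O=C(OCC(c1ccccc1)c1ccccc1)[C@](C)(CC=C(C)C)C(=O)CC(=O)CC(=O)CCC | intermediate
14 | (R)-2-butanoyl-3,5-dihydroxy-4-methyl-4-(3-methylbut-2-enyl)cyclohexa-2,5-dien-1-one | CCCC(=O)C1=C(O)[C@](C)(CC=C(C)C)C(O)=CC1=O | intermediate
15 | phloroglucinol | Oc1cc(O)cc(O)c1 | starting material
16 | butanoyl chloride | CCCC(=O)Cl | starting material
17 | 1-(2,4,6-trihydroxyphenyl)butan-1-one | CCCC(=O)c1c(O)cc(O)cc1O | intermediate
18 | 1-(2,6-dihydroxy-4-methoxyphenyl)butan-1-one | CCCC(=O)c1c(O)cc(OC)cc1O | intermediate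
19 | 1-{3-[(dimethylamino)methyl]-2,6-dihydroxy-4-methoxyphenyl}butan-1-one | CCCC(=O)c1c(O)cc(OC)c(CN(C)C)c1O | intermediate
20 | 2-butanoyl-3-hydroxy-5-methoxy-6-methylidenecyclohexa-2,4-dien-1-one | C=C1C(=O)C(C(=O)CCC)=C(O)C=C1OC | intermediate
21 | elaphopilosin A, (R)-2-butanoyl-6-[(3-butanoyl-2,4-dihydroxy-6-methoxyphenyl)methyl]-3,5-dihydroxy-4-methyl-4-(3-methylbut-2-enyl)cyclohexa-2,5-dien-1-one | CCCC(=O)C1=C(O)[C@](C)(CC=C(C)C)C(O)=C(Cc2c(OC)cc(O)c(C(=O)CCC)c2O)C1=O | target

Total step count: 10. Longest linear sequence: 7 (steps 1 to 6 and 10).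

**Steps most likely to fail**

Step 6. What may go wrong:
- proton removal from the propyl-side CH2 of 11 in competition with the methyl group;
- O-acylation;
- base-induced loss of the 2,2-diphenylethyl group before the slow closure onto the hindered ester.

The fallback uses a symmetrical dinucleophile and completes the side chain after ring closure. It sets out from 10 and comes back at 14. Pentane-2,4-dione and LiN(iPr)2 (2 equiv per diketone, THF, 0 °C) give dilithium penta-1,3-diene-2,4-diolate F1, which has only one kind of terminal carbon. With 10 it should give 2,2-diphenylethyl (R)-2-methyl-2-(3-methylbut-2-enyl)-3,5,7-trioxooctanoate F2. This closes as in step 6 to (R)-2-acetyl-3,5-dihydroxy-4-methyl-4-(3-methylbut-2-enyl)cyclohexa-2,5-dien-1-one F3, which is still chiral. LiN(iPr)2 (3.2 equiv, THF, −78 → 0 °C) then forms the trilithium trianion F4. Ethyl iodide alkylates F4 at the side-chain CH2, the last-formed carbanion, and acidification gives 14.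

Step 3. What may go wrong:
- insufficient facial discrimination in the ion pair with the small prenyl electrophile;
- hydrolysis of the primary ester by the concentrated base.

The fallback replaces catalysis by resolution. It sets out from 1 (with 6 and 4) and comes back at 9. Compound 1 is alkylated with 6 (K2CO3, DMF, 23 °C) to the achiral 2,2,5-trimethyl-5-(3-methylbut-2-enyl)-1,3-dioxane-4,6-dione F5. F5 is opened by 4 (Et3N, 4-(dimethylamino)pyridine, toluene, 90 °C) to racemic 2-[(2,2-diphenylethoxy)carbonyl]-2,5-dimethylhex-4-enoic acid F6. Fractional crystallisation with 1-phenylethylamine, using the enantiomer that gives the less soluble salt of the R acid, should give the 1-phenylethylammonium (R)-carboxylate salt F7. Cold dilute H3PO4 releases 9 from F7.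

Step 10. What may go wrong:
- exchange of the methylene bridge between the partners, which leads to both symmetrical dimers;
- capture of the quinone methide by a second molecule of 19.

The fallback uses reductive alkylation in place of quinone methide capture. It sets out from 18 and 14 and comes back at 21. Vilsmeier-Haack formylation of 18 (POCl3, DMF, EtOAc, 0 → 23 °C; H2O) gives 3-butanoyl-2,4-dihydroxy-6-methoxybenzaldehyde F8. F8, 14, L-proline (cat.) and diethyl 2,6-dimethyl-1,4-dihydropyridine-3,5-dicarboxylate (Hantzsch ester) are combined in CH2Cl2 at 23 °C. They undergo Knoevenagel condensation to the arylidene trione F9. F9 is reduced in the flask by hydride transfer to its benzylic carbon and gives 21, so that no reversible bridge-forming electrophile persists.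

**Further compounds**
F1 | step 6 | dilithium penta-1,3-diene-2,4-diolate | [Li+].[Li+].C=C([O-])C=C(C)[O-]
F2 | step 6 | 2,2-diphenylethyl (R)-2-methyl-2-(3-methylbut-2-enyl)-3,5,7-trioxooctanoate | O=C(OCC(c1ccccc1)c1ccccc1)[C@](C)(CC=C(C)C)C(=O)CC(=O)CC(C)=O
F3 | step 6 | (R)-2-acetyl-3,5-dihydroxy-4-methyl-4-(3-methylbut-2-enyl)cyclohexa-2,5-dien-1-one | CC(=O)C1=C(O)[C@](C)(CC=C(C)C)C(O)=CC1=O
F4 | step 6 | trilithium trianion of F3 | [Li+].[Li+].[Li+].C=C([O-])C1=C([O-])[C@](C)(CC=C(C)C)C([O-])=CC1=O
F5 | step 3 | 2,2,5-trimethyl-5-(3-methylbut-2-enyl)-1,3-dioxane-4,6-dione | CC(C)=CCC1(C)C(=O)OC(C)(C)OC1=O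
F6 | step 3 | racemic 2-[(2,2-diphenylethoxy)carbonyl]-2,5-dimethylhex-4-enoic acid | O=C(OCC(c1ccccc1)c1ccccc1)C(C)(CC=C(C)C)C(=O)O
F7 | step 3 | 1-phenylethylammonium (R)-2-[(2,2-diphenylethoxy)carbonyl]-2,5-dimethylhex-4-enoate (configuration of the amine not encoded in the SMILES) | O=C(OCC(c1ccccc1)c1ccccc1)[C@](C)(CC=C(C)C)C(=O)[O-].CC([NH3+])c1ccccc1
F8 | step 10 | 3-butanoyl-2,4-dihydroxy-6-methoxybenzaldehyde | CCCC(=O)c1c(O)cc(OC)c(C=O)c1O
F9 | step 10 | (S)-2-butanoyl-6-[(3-butanoyl-2,4-dihydroxy-6-methoxyphenyl)methylidene]-3-hydroxy-4-methyl-4-(3-methylbut-2-enyl)cyclohex-2-ene-1,5-dione | CCCC(=O)C1=C(O)[C@](C)(CC=C(C)C)C(=O)C(=Cc2c(OC)cc(O)c(C(=O)CCC)c2O)C1=O
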